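**Retrosynthetic overview**
- The seven-membered dioxepinone is formed last by a ring expansion: a spiro 1,3-benzodioxin-4-one (an o-quinone mono-ketal on ring B) undergoes a 1,2-acyloxy shift from the spiro carbon to the neighbouring C–H carbon (6 → 7 ring). The spiro ketal comes from oxidative ipso-cyclisation of a depside.
- The depside is disconnected at the ester bond into haematommic acid (ring A) and the 7-OH of 7,8-dihydroxy-2,2,5-trimethylchroman-4-one (ring B plus pyranone).
- The chromanone comes from 5-methylpyrogallol and 3-methylbut-2-enoic acid (acylation, then oxa-Michael closure). The symmetry of the triol leaves no regiochemical choice. The triol comes from p-cresol by double ortho-formylation and Dakin oxidation.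
- Ring A is built from two molecules of methyl acetoacetate (Claisen, aldol, aromatisation), then formylated at C3 and de-esterified.
- Ring order: benzene ring A (built), benzene ring B (from p-cresol), pyranone, transient spiro-dioxinone, dioxepinone.

Assumption: the target has no stereocentre (it is achiral), so there is no enantiomer to select. The only stereocentre on the route is the transient spiro carbon of 14, which is racemic and disappears on aromatisation.

**Route**

Step 1
Reactants: 1 methyl acetoacetate (2 equiv)
Product: 3 methyl 2,4-dihydroxy-6-methylbenzoate (methyl orsellinate), via methyl 3,5,7-trioxooctanoate 2 (not isolated)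
Conditions: NaH (1.0 equiv), THF, 0 °C; n-BuLi (1.0 equiv), −78 °C → rt, then reflux; aq. HCl
Reagents that add atoms: none
Why: The γ-carbanion of the acetoacetate dianion attacks the ester of a second molecule (Claisen condensation) and the triketo ester 2 closes by intramolecular aldol condensation (C2 onto C7) and aromatises, a known biomimetic self-condensation of this substrate; no stereocentre.

Step 2
Reactants: 3 methyl 2,4-dihydroxy-6-methylbenzoate
Product: 4 methyl 3-formyl-2,4-dihydroxy-6-methylbenzoate (methyl haematommate)
Conditions: Cl2CHOMe (1.2 equiv), TiCl4 (2.2 equiv), CH2Cl2, −10 → 0 °C; 1 M HCl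
Reagents that add atoms: dichloromethyl methyl ether, COC(Cl)Cl (formyl C); water, O (formyl O)
Why: Rieche formylation, in which titanium chelated by the two phenolic oxygens steers the electrophile to C3 between them (the minor 5-formyl isomer is removed by crystallisation or chromatography); no stereocentre.

Step 3
Reactants: 4 methyl 3-formyl-2,4-dihydroxy-6-methylbenzoate
Product: 5 3-formyl-2,4-dihydroxy-6-methylbenzoic acid (haematommic acid)
Conditions: conc. H2SO4, 0 °C → rt, 30 min; pour onto ice
Reagents that add atoms: water, O
Why: AAC1 hydrolysis of a 2,6-disubstituted benzoate through the acylium ion, the classical way to open hindered orsellinate-type esters without the decarboxylation seen in hot alkali; the protonated aldehyde survives.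

Step 4
Reactants: 6 4-methylphenol (p-cresol)
Product: 7 2-hydroxy-5-methylbenzene-1,3-dicarbaldehyde
Conditions: (CH2)6N4 (4 equiv), CF3CO2H, reflux, 24 h; 4 M HCl, rt
Reagents that add atoms: hexamethylenetetramine, C1N2CN3CN1CN(C2)C3 (both formyl C); water, O (both formyl O)
Why: Double Duff reaction (aminomethylation, hydride transfer, hydrolysis) at the two ortho positions, the para position being blocked by the methyl group.

Step 5
Reactants: 7 2-hydroxy-5-methylbenzene-1,3-dicarbaldehyde
Product: 9 5-methylbenzene-1,2,3-triol (5-methylpyrogallol), via bis-formate 8 (not isolated)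
Conditions: 30% H2O2 (2.5 equiv), B(OH)3, cat. H2SO4, THF, rt, Ar; aq. Na2SO3
Reagents that add atoms: hydrogen peroxide, OO
Why: Double Dakin oxidation (aryl migration in each peroxide adduct gives the formate, hydrolysed in situ), with boric acid holding the triol as a borate to prevent over-oxidation.

Step 6
Reactants: 9 5-methylbenzene-1,2,3-triol; 10 3-methylbut-2-enoic acid
Product: 12 7,8-dihydroxy-2,2,5-trimethylchroman-4-one, via aryl enone 11 (not isolated)
Conditions: P2O5–MeSO3H (Eaton's reagent), 70 °C, 1 h; ice–water
Reagents that add atoms: none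
Why: Friedel–Crafts acylation followed by 6-endo oxa-Michael closure; the two free ring positions of 9 are equivalent by symmetry and each has only one ortho OH, so only this chromanone can form.

Step 7
Reactants: 5 3-formyl-2,4-dihydroxy-6-methylbenzoic acid; 12 7,8-dihydroxy-2,2,5-trimethylchroman-4-one
Product: 13 8-hydroxy-2,2,5-trimethyl-4-oxochroman-7-yl 3-formyl-2,4-dihydroxy-6-methylbenzoate (depside)
Conditions: DCC (1.1 equiv), THF–toluene, 0 °C → rt, 12 h
Reagents that add atoms: none
Why: Carbodiimide aryl-ester formation (Steglich type); the 7-OH is the most acidic phenol (para to C4=O), so it protonates the O-acylisourea and its phenoxide is acylated, while both OH groups of 5 are hydrogen-bonded to carbonyls and the 8-OH stays free.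

Step 8
Reactants: 13 8-hydroxy-2,2,5-trimethyl-4-oxochroman-7-yl 3-formyl-2,4-dihydroxy-6-methylbenzoate
Product: 15 4-formyl-3,6-dihydroxy-1,9-dimethyl-11H-dibenzo[b,e][1,4]dioxepin-11-one carrying a 2,2-dimethyl-2,3-dihydro-4H-pyran-4-one fused at C7 (ring O) / C8 (C=O) (target), via spiro quinone ketal 14 (not isolated)
Conditions: PhI(OAc)2 (1.0 equiv), (CF3)2CHOH–CH2Cl2 (1:4), −40 °C, 15 min; then TfOH (10 mol %), −40 → 0 °C
Reagents that add atoms: none
Why: Proposed new method: the λ3-iodane oxidises the only electron-rich, non-chelated phenol (8-OH) to a phenoxonium ion, and the tethered ring-A 2-OH adds ipso at C7 (6-exo, the same spiro-1,3-benzodioxin-4-one geometry as the Meisenheimer intermediate of depside Smiles rearrangements) to give the o-quinone mono(acyl aryl) ketal 14; acid, added only after the oxidant is consumed so that the product phenol never meets it, protonates the dienone, the ester carbonyl O bridges to C6 (1,3-dioxolan-2-ylium), the C7–O(acyl) bond breaks and loss of H-6 rearomatises, a net ionic 1,2-acyloxy shift that enlarges the six-membered dioxinone to the seven-membered dioxepinone and places the ester O next to CH3 and the ether O next to the free OH; closest known reactions are hypervalent-iodine dearomative spiroketalisation of phenols, the acid-catalysed acyloxy migration of Wessely o-quinol acetates (dienone–phenol type) and the grisadienedione → depsidone ring expansion.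

**Compound list**
1 | methyl acetoacetate (methyl 3-oxobutanoate) | COC(=O)CC(C)=O | starting material
2 | methyl 3,5,7-trioxooctanoate | COC(=O)CC(=O)CC(=O)CC(C)=O | intermediate (not isolated)
3 | methyl 2,4-dihydroxy-6-methylbenzoate (methyl orsellinate) | COC(=O)c1c(C)cc(O)cc1O | intermediate
4 | methyl 3-formyl-2,4-dihydroxy-6-methylbenzoate (methyl haematommate) | COC(=O)c1c(C)cc(O)c(C=O)c1O | intermediate
5 | 3-formyl-2,4-dihydroxy-6-methylbenzoic acid (haematommic acid) | OC(=O)c1c(C)cc(O)c(C=O)c1O | intermediate
6 | 4-methylphenol (p-cresol) | Cc1ccc(O)cc1 | starting material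
7 | 2-hydroxy-5-methylbenzene-1,3-dicarbaldehyde | Cc1cc(C=O)c(O)c(C=O)c1 | intermediate
8 | 2-hydroxy-5-methyl-1,3-phenylene diformate | Cc1cc(OC=O)c(O)c(OC=O)c1 | intermediate (not isolated)
9 | 5-methylbenzene-1,2,3-triol (5-methylpyrogallol) | Cc1cc(O)c(O)c(O)c1 | intermediate
10 | 3-methylbut-2-enoic acid | CC(C)=CC(O)=O | starting material
11 | 3-methyl-1-(2,3,4-trihydroxy-6-methylphenyl)but-2-en-1-one | CC(C)=CC(=O)c1c(C)cc(O)c(O)c1O | intermediate (not isolated)
12 | 7,8-dihydroxy-2,2,5-trimethylchroman-4-one | CC1(C)CC(=O)c2c(C)cc(O)c(O)c2O1 | intermediate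
13 | 8-hydroxy-2,2,5-trimethyl-4-oxochroman-7-yl 3-formyl-2,4-dihydroxy-6-methylbenzoate | Cc1cc(O)c(C=O)c(O)c1C(=O)Oc1cc(C)c2C(=O)CC(C)(C)Oc2c1O | intermediate
14 | 8-formyl-7-hydroxy-2',2',5,5'-tetramethyl-2',3'-dihydrospiro[1,3-benzodioxine-2,7'-chromene]-4,4',8'-trione (racemic spiro centre) | Cc1cc(O)c(C=O)c2c1C(=O)OC1(O2)C=C(C)C3=C(OC(C)(C)CC3=O)C1=O | intermediate (not isolated)
15 | 4-formyl-3,6-dihydroxy-1,9-dimethyl-11H-dibenzo[b,e][1,4]dioxepin-11-one with a 2,2-dimethyl-2,3-dihydro-4H-pyran-4-one fused at C7 (ring O) and C8 (C=O); achiral | Cc1cc(O)c(C=O)c2c1C(=O)Oc1c(C)c3c(c(O)c1O2)OC(C)(C)CC3=O | target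

**Totals**
Total steps: 8. Longest linear sequence: 5 (steps 1, 2, 3, 7, 8 or steps 4, 5, 6, 7, 8).

**Three steps most likely to fail**

Step 8 (the proposed new step). Risks are attack of external nucleophiles at the methyl-bearing para carbon (p-quinol or quinone methide), solvolysis of 14 to an o-quinone plus free acid, and ionisation of 14 back to the phenoxonium ion instead of acyloxy migration. The fallback uses known chemistry, sets out from depside 13 and returns to 15. K2CO3 in DMSO at rt effects the Smiles rearrangement known for depsides (the ring-A 2-phenoxide attacks C7, which is para to the chromanone carbonyl, and carboxylate leaves), giving 3-formyl-4-hydroxy-2-[(8-hydroxy-2,2,5-trimethyl-4-oxochroman-7-yl)oxy]-6-methylbenzoic acid F1. NBS (1.0 equiv, MeCN, 0 °C) brominates the only free position of the electron-rich ring, giving 2-[(6-bromo-8-hydroxy-2,2,5-trimethyl-4-oxochroman-7-yl)oxy]-3-formyl-4-hydroxy-6-methylbenzoic acid F2. CuI/1,10-phenanthroline with Cs2CO3 in DMF at 110 °C then closes the lactone by Ullmann-type O-arylation of the carboxylate, which gives 15.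

Step 7. Risks are acylation at the 8-OH, self-esterification of 5 through its 4-OH, N-acylurea formation with the hindered acid, and 7-O → 8-O acyl migration. The fallback masks the donor phenols so that a base-assisted, 7-phenoxide-selective acylation can be used; it sets out from acid 5 and returns to 13. Ac2O in pyridine gives 2,4-diacetoxy-3-formyl-6-methylbenzoic acid F3. Coupling with 12 (DCC, cat. DMAP, CH2Cl2, 0 °C) gives 8-hydroxy-2,2,5-trimethyl-4-oxochroman-7-yl 2,4-diacetoxy-3-formyl-6-methylbenzoate F4. NH4OAc in aqueous MeOH at rt removes the two unhindered aryl acetates while the 2,6-disubstituted benzoate stays intact, which gives 13.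

Step 5. The risk is over-oxidation of the air-sensitive pyrogallol under peroxide conditions. The fallback avoids oxidation at the triol stage, sets out from p-cresol 6 (bypassing 7) and returns to 9. Br2 (2 equiv, CH2Cl2, 0 °C) gives 2,6-dibromo-4-methylphenol F5. NaOMe with cat. CuI in MeOH–DMF at 110 °C gives 2,6-dimethoxy-4-methylphenol F6. BBr3 in CH2Cl2 (−78 °C → rt) cleaves both methyl ethers to give 9.

**Further compounds**
F1 | step 8 | 3-formyl-4-hydroxy-2-[(8-hydroxy-2,2,5-trimethyl-4-oxochroman-7-yl)oxy]-6-methylbenzoic acid | Cc1cc(O)c(C=O)c(Oc2cc(C)c3C(=O)CC(C)(C)Oc3c2O)c1C(=O)O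
F2 | step 8 | 2-[(6-bromo-8-hydroxy-2,2,5-trimethyl-4-oxochroman-7-yl)oxy]-3-formyl-4-hydroxy-6-methylbenzoic acid | Cc1cc(O)c(C=O)c(Oc2c(Br)c(C)c3C(=O)CC(C)(C)Oc3c2O)c1C(=O)O
F3 | step 7 | 2,4-diacetoxy-3-formyl-6-methylbenzoic acid | Cc1cc(OC(C)=O)c(C=O)c(OC(C)=O)c1C(=O)O
F4 | step 7 | 8-hydroxy-2,2,5-trimethyl-4-oxochroman-7-yl 2,4-diacetoxy-3-formyl-6-methylbenzoate | Cc1cc(OC(C)=O)c(C=O)c(OC(C)=O)c1C(=O)Oc1cc(C)c2C(=O)CC(C)(C)Oc2c1O
F5 | step 5 | 2,6-dibromo-4-methylphenol | Cc1cc(Br)c(O)c(Br)c1
F6 | step 5 | 2,6-dimethoxy-4-methylphenol | COc1cc(C)cc(OC)c1O
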